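**Plan**

1. Numbering: the target is (1R,3Z,7Z,11R,12S,15S)-4,8-dimethyl-15-(4-methylpent-3-en-1-yl)spiro[bicyclo[9.3.1]pentadeca-3,7-diene-12,2'-oxirane]-15-carbaldehyde; the cyclohexane is C1, C11, C12, C13, C14, C15 (C15 quaternary), the nine-carbon bridge is C2–C10.
2. Cuts, in retrosynthetic order: CHO from CH2OH; C4–C5 (macrocyclic B-alkyl Suzuki coupling); C3=C4 (iodoethylidene Wittig on a lactol); oxirane from the C12 ketone; C1–C14 (radical closure of the cyclohexanone); C11–C15 (Ireland–Claisen); ester C–O.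
3. Enabling feature: the formyl carbon on C15 and C2 on the neighbouring C1 are cis on the cyclohexane, so the chain O–CH2–C15–C1=C2–C3(=O) can be held as one unsaturated δ-lactone ring (a 5,6-dihydropyran-2-one) whose β-carbon is C1 and whose quaternary carbon C15 carries the tether.
4. Forward: a 3,6-dihydro-2H-pyran-3-ol is acylated and rearranged (C15, C11), its ring CH2 is oxidised to the lactone, a vinyl ketone radical closes the cyclohexanone onto the lactone (C1), the ketone becomes the oxirane, the lactol releases the C3 aldehyde for the Z-iodoalkene, and the twelve-membered ring is closed before the final oxidation.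
5. Stereochemistry: one CBS reduction; suprafacial [3,3] transfer to C15 and chair control at C11; cis ring fusion at C1; equatorial ylide attack at C12; both Z olefins come from stereodefined iodoalkenes coupled with retention.

Key step: step 13

Remark: the SMILES is taken literally, so both ring olefins are Z and the two ends of the nine-carbon bridge (C2 and C10) lie on opposite faces of the cyclohexane.

**Route**

Step 1
Reactants: 1 2H-pyran-3,5(4H,6H)-dione
Product: 2 5-ethoxy-2H-pyran-3(6H)-one
Conditions: EtOH, TsOH (cat.), toluene, reflux, Dean–Stark trap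
Reagents that add atoms: ethanol, CCO
Why: Acid-catalysed enol ether formation on the symmetrical cyclic 1,3-dione gives the vinylogous ester, and the symmetry of 1 removes any regiochemical question.

Step 2
Reactants: 2 5-ethoxy-2H-pyran-3(6H)-one; 3 5-bromo-2-methylpent-2-ene
Product: 6 5-(4-methylpent-3-en-1-yl)-2H-pyran-3(6H)-one, via homoprenylmagnesium bromide 4 (not isolated), via bromomagnesium alkoxide adduct 5 (not isolated)
Conditions: 3, Mg, THF, rt; then 2, THF, 0 °C; then 1 M HCl, rt
Reagents that add atoms: water, O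
Why: Stork–Danheiser sequence: 1,2-addition of the Grignard reagent to the vinylogous ester carbonyl followed by acid hydrolysis of the enol ether carbinol transposes the enone and places the homoprenyl group on its β-carbon (the future C15).

Step 3
Reactants: 6 5-(4-methylpent-3-en-1-yl)-2H-pyran-3(6H)-one
Product: 7 (3S)-5-(4-methylpent-3-en-1-yl)-3,6-dihydro-2H-pyran-3-ol
Conditions: (S)-2-methyl-CBS-oxazaborolidine (10 mol %), catecholborane, toluene, −78 °C
Reagents that add atoms: none
Why: Corey–Bakshi–Shibata 1,2-reduction, in which the alkenyl carbon is the large and the O–CH2 carbon the small carbonyl substituent, should give the (S)-carbinol, the only external source of absolute configuration in the route, while catecholborane at low temperature leaves the trisubstituted olefin alone.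

Step 4
Reactants: 8 but-2-yn-1-ol
Product: 10 (2Z)-3-iodobut-2-en-1-ol, via cyclic alkenylaluminate 9 (not isolated)
Conditions: NaAlH2(OCH2CH2OMe)2, Et2O, 0 °C to rt; then I2, −78 °C
Reagents that add atoms: iodine, [I][I]
Why: Hydroxyl-directed trans-hydroalumination of the propargylic alcohol places aluminium on C3 cis to the carbinol carbon and iodinolysis with retention gives the (Z)-iodoalkene, which fixes the geometry of the C7=C8 olefin of the target.

Step 5
Reactants: 10 (2Z)-3-iodobut-2-en-1-ol; 11 ethyl but-3-enoate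
Product: 13 ethyl (5Z)-7-hydroxy-5-methylhept-5-enoate, via alkylborane 12 (not isolated)
Conditions: 11, 9-BBN, THF, 0 °C to rt; then 10, Pd(dppf)Cl2 (5 mol %), K3PO4, DMF/H2O, rt
Reagents that add atoms: none
Why: B-alkyl Suzuki–Miyaura coupling of the anti-Markovnikov borane of 11 with the iodoalkene proceeds with retention of olefin geometry and tolerates the free hydroxyl and the ester.

Step 6
Reactants: 13 ethyl (5Z)-7-hydroxy-5-methylhept-5-enoate
Product: 14 ethyl (5Z)-5-methyl-7-oxohept-5-enoate
Conditions: TEMPO (10 mol %), PhI(OAc)2, CH2Cl2, rt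
Reagents that add atoms: none
Why: Nitroxyl-catalysed oxidation of the primary allylic alcohol under nearly neutral conditions should give the (Z)-enal without isomerisation to the (E)-isomer, as is known for nerol.

Step 7
Reactants: 14 ethyl (5Z)-5-methyl-7-oxohept-5-enoate
Product: 15 ethyl (5Z)-5-methylocta-5,7-dienoate
Conditions: [Ph3PCH3]Br, KN(SiMe3)2, THF, −78 °C to 0 °C
Reagents that add atoms: methyltriphenylphosphonium bromide, C[P+](c1ccccc1)(c1ccccc1)c1ccccc1.[Br-]
Why: Wittig methylenation of the aldehyde, which reacts much faster than the ester, gives the terminal (Z)-diene that later serves as the site of hydroboration.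

Step 8
Reactants: 15 ethyl (5Z)-5-methylocta-5,7-dienoate
Product: 16 (5Z)-5-methylocta-5,7-dienoic acid
Conditions: LiOH, THF/H2O, rt; then cold 1 M HCl to pH 3
Reagents that add atoms: lithium hydroxide, [Li+].[OH-]
Why: Saponification of the unhindered ethyl ester gives the acid needed for acylation of 7 and leaves the diene untouched.

Step 9
Reactants: 7 (3S)-5-(4-methylpent-3-en-1-yl)-3,6-dihydro-2H-pyran-3-ol; 16 (5Z)-5-methylocta-5,7-dienoic acid
Product: 17 (3S)-5-(4-methylpent-3-en-1-yl)-3,6-dihydro-2H-pyran-3-yl (5Z)-5-methylocta-5,7-dienoate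
Conditions: DCC, DMAP (cat.), CH2Cl2, 0 °C to rt
Reagents that add atoms: none
Why: Steglich esterification joins the two fragments at the allylic carbinol under neutral conditions with retention at the carbinol carbon.

Step 10
Reactants: 17 (3S)-5-(4-methylpent-3-en-1-yl)-3,6-dihydro-2H-pyran-3-yl (5Z)-5-methylocta-5,7-dienoate
Product: 20 (2R,5Z)-5-methyl-2-[(3S)-3-(4-methylpent-3-en-1-yl)-3,6-dihydro-2H-pyran-3-yl]octa-5,7-dienoic acid, via (E)-silyl ketene acetal 18 (not isolated), via trimethylsilyl ester 19 (not isolated)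
Conditions: LiN(i-Pr)2, THF, −78 °C; Me3SiCl, Et3N, −78 °C to rt, then 55 °C; aq. HCl work-up
Reagents that add atoms: none
Why: Ireland–Claisen rearrangement: the [3,3] shift is suprafacial on the dihydropyran ring, so the carbinol C–O bond is exchanged for the C11–C15 bond on the same ring face (quaternary C15 set), and the (E)-silyl ketene acetal from kinetic enolisation in THF should react through a chair transition state, made accessible because the ring atom facing the ketene acetal is oxygen, to give the C11 configuration shown.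

Step 11
Reactants: 20 (2R,5Z)-5-methyl-2-[(3S)-3-(4-methylpent-3-en-1-yl)-3,6-dihydro-2H-pyran-3-yl]octa-5,7-dienoic acid
Product: 21 (2R,5Z)-5-methyl-2-[(3S)-3-(4-methylpent-3-en-1-yl)-6-oxo-3,6-dihydro-2H-pyran-3-yl]octa-5,7-dienoic acid
Conditions: C5H5NH[CrO3Cl] (4 equiv), CH2Cl2, reflux
Reagents that add atoms: pyridinium chlorochromate, [O-][Cr](=O)(=O)Cl.c1cc[nH+]cc1
Why: The ring CH2 that is both allylic and next to the ring oxygen is oxidised by hexavalent chromium to the carbonyl (the known conversion of 5,6-dihydro-2H-pyrans into 5,6-dihydro-2H-pyran-2-ones), giving the α,β-unsaturated δ-lactone, while the other allylic positions lack the activating oxygen and should react far more slowly.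

Step 12
Reactants: 21 (2R,5Z)-5-methyl-2-[(3S)-3-(4-methylpent-3-en-1-yl)-6-oxo-3,6-dihydro-2H-pyran-3-yl]octa-5,7-dienoic acid
Product: 23 (5S)-5-(4-methylpent-3-en-1-yl)-5-[(4R,7Z)-7-methyl-3-oxodeca-1,7,9-trien-4-yl]-5,6-dihydro-2H-pyran-2-one, via acid chloride 22 (not isolated)
Conditions: 1-chloro-N,N,2-trimethylprop-1-en-1-amine, CH2Cl2, 0 °C to rt; then CH2=CHSnBu3, Pd(PPh3)4 (5 mol %), THF, 50 °C
Reagents that add atoms: tributyl(vinyl)stannane, C=C[Sn](CCCC)(CCCC)CCCC
Why: Neutral formation of the acid chloride and Stille acylation give the vinyl ketone chemoselectively, since only the acyl chloride adds oxidatively to zerovalent palladium while the lactone is inert, and no base is present that could epimerise C11.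

Step 13
Reactants: 23 (5S)-5-(4-methylpent-3-en-1-yl)-5-[(4R,7Z)-7-methyl-3-oxodeca-1,7,9-trien-4-yl]-5,6-dihydro-2H-pyran-2-one
Product: 24 (4aR,8R,8aS)-8-[(3Z)-3-methylhexa-3,5-dien-1-yl]-8a-(4-methylpent-3-en-1-yl)hexahydro-1H-isochromene-3,7(4H,8H)-dione
Conditions: Ru(bpy)3Cl2 (2.5 mol %), i-Pr2NEt, HCO2H, MeCN (0.01 M), blue LEDs, rt
Reagents that add atoms: none
Why: The photoexcited ruthenium complex is quenched by the amine and its reduced form transfers an electron to the acid-activated vinyl ketone, giving a neutral 1-hydroxyallyl radical that bonds through its terminal carbon (C14) to the lactone β-carbon (C1), after which the α-lactone radical is reduced and protonated and the enol tautomerises to the C12 ketone. The closest known reaction type is the photocatalytic reductive cyclisation of enones onto tethered α,β-unsaturated esters in the presence of a Brønsted acid, itself a relative of the electroreductive β,β-coupling of two Michael acceptors. The cyclohexanone ring closes in the 6-exo-trig mode with respect to the lactone olefin. The only new stereocentre, C1, is controlled by the dihydropyranone ring: the tether starts at the adjacent quaternary carbon C15 and can reach C1 only from the face it occupies, so the two rings must be cis-fused, which places C2 cis to the oxygen-bearing CH2 on C15 and trans to the homoprenyl group. The step needs bonding through C14 (not through the α-carbon C13) and cyclisation before simple reduction of the enone; the neutral radical pathway without an enolate, the polarity match between the nucleophilic radical and the electron-poor lactone, the geminal substitution at C15 and high dilution should secure this, and the remaining olefins are unactivated and cannot be reached through a five- or six-membered transition state.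

Step 14
Reactants: 24 (4aR,8R,8aS)-8-[(3Z)-3-methylhexa-3,5-dien-1-yl]-8a-(4-methylpent-3-en-1-yl)hexahydro-1H-isochromene-3,7(4H,8H)-dione
Product: 25 (2S,4a'R,8'R,8a'S)-8'-[(3Z)-3-methylhexa-3,5-dien-1-yl]-8a'-(4-methylpent-3-en-1-yl)hexahydrospiro[oxirane-2,7'-isochromen]-3'(4'H)-one
Conditions: Me3S(O)I, NaH, DMSO/THF, rt
Reagents that add atoms: trimethylsulfoxonium iodide, C[S+](C)(C)=O.[I-]
Why: Corey–Chaykovsky methylenation of the ketone, which is far more reactive towards the ylide than the lactone: in the cis-fused bicycle the homoprenyl group on C15 is axial and 1,3 to the carbonyl and blocks the axial trajectory, and the sulfoxonium ylide in any case favours the equatorial C–C bond, so the CH2 should enter cis to the CH2O group on C15 and the oxygen cis to the homoprenyl group, as in the target.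

Step 15
Reactants: 25 (2S,4a'R,8'R,8a'S)-8'-[(3Z)-3-methylhexa-3,5-dien-1-yl]-8a'-(4-methylpent-3-en-1-yl)hexahydrospiro[oxirane-2,7'-isochromen]-3'(4'H)-one
Product: 26 (2S,4a'R,8'R,8a'S)-8'-[(3Z)-3-methylhexa-3,5-dien-1-yl]-8a'-(4-methylpent-3-en-1-yl)octahydrospiro[oxirane-2,7'-isochromen]-3'-ol (lactol, both C3' epimers)
Conditions: i-Bu2AlH, CH2Cl2, −78 °C; aq. KNaC4H4O6 work-up
Reagents that add atoms: none
Why: Partial reduction of the δ-lactone at low temperature stops at the lactol, which masks the C3 aldehyde and the C15 hydroxymethyl group at the same time, and the oxirane is not attacked at −78 °C.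

Step 16
Reactants: 26 (2S,4a'R,8'R,8a'S)-8'-[(3Z)-3-methylhexa-3,5-dien-1-yl]-8a'-(4-methylpent-3-en-1-yl)octahydrospiro[oxirane-2,7'-isochromen]-3'-ol
Product: 27 [(3S,4R,5S,6R)-6-[(2Z)-3-iodobut-2-en-1-yl]-4-[(3Z)-3-methylhexa-3,5-dien-1-yl]-5-(4-methylpent-3-en-1-yl)-1-oxaspiro[2.5]octan-5-yl]methanol
Conditions: [Ph3PEt]I, n-BuLi, THF, rt; I2, −78 °C; NaN(SiMe3)2, −20 °C; then 26, −78 to −20 °C
Reagents that add atoms: ethyltriphenylphosphonium iodide, CC[P+](c1ccccc1)(c1ccccc1)c1ccccc1.[I-]; iodine, [I][I]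
Why: Stork–Zhao-type Wittig olefination of the lactol through its open hydroxy aldehyde with the α-iodoethylidene ylide gives the (Z)-2-iodoalkene with iodine cis to C2, which fixes the geometry of the later C3=C4 olefin and frees the hydroxymethyl group on C15 in the same operation.

Step 17
Reactants: 27 [(3S,4R,5S,6R)-6-[(2Z)-3-iodobut-2-en-1-yl]-4-[(3Z)-3-methylhexa-3,5-dien-1-yl]-5-(4-methylpent-3-en-1-yl)-1-oxaspiro[2.5]octan-5-yl]methanol
Product: 29 [(1R,3Z,7Z,11R,12S,15S)-4,8-dimethyl-15-(4-methylpent-3-en-1-yl)spiro[bicyclo[9.3.1]pentadeca-3,7-diene-12,2'-oxiran]-15-yl]methanol, via bis-borylated adduct 28 (not isolated)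
Conditions: 9-BBN (3 equiv), THF, rt; then slow addition to Pd(dppf)Cl2 (20 mol %), AsPh3, Cs2CO3, DMF/THF/H2O (2 mM), 50 °C
Reagents that add atoms: none
Why: 9-BBN adds only to the terminal CH2 of the diene because the trisubstituted olefins and the iodoalkene are too hindered, and intramolecular B-alkyl Suzuki–Miyaura coupling of the primary borane with the (Z)-iodoalkene forms the C4–C5 bond with retention and closes the twelve-membered ring under high dilution.

Step 18
Reactants: 29 [(1R,3Z,7Z,11R,12S,15S)-4,8-dimethyl-15-(4-methylpent-3-en-1-yl)spiro[bicyclo[9.3.1]pentadeca-3,7-diene-12,2'-oxiran]-15-yl]methanol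
Product: 30 (1R,3Z,7Z,11R,12S,15S)-4,8-dimethyl-15-(4-methylpent-3-en-1-yl)spiro[bicyclo[9.3.1]pentadeca-3,7-diene-12,2'-oxirane]-15-carbaldehyde
Conditions: Dess–Martin periodinane, NaHCO3, CH2Cl2, 0 °C to rt
Reagents that add atoms: none
Why: Buffered Dess–Martin oxidation of the neopentyl primary alcohol gives the aldehyde, which has no α-hydrogen and cannot epimerise, without touching the oxirane or the olefins.

**Compound list**

1 | 2H-pyran-3,5(4H,6H)-dione | O=C1CC(=O)COC1 | starting material
2 | 5-ethoxy-2H-pyran-3(6H)-one | CCOC1=CC(=O)COC1 | intermediate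
3 | 5-bromo-2-methylpent-2-ene | CC(C)=CCCBr | starting material
4 | (4-methylpent-3-en-1-yl)magnesium bromide | CC(C)=CCC[Mg]Br | intermediate
5 | bromomagnesium alkoxide of 5-ethoxy-3-(4-methylpent-3-en-1-yl)-3,6-dihydro-2H-pyran-3-ol (racemic) | CCOC1=CC(CCC=C(C)C)(O[Mg]Br)COC1 | intermediate
6 | 5-(4-methylpent-3-en-1-yl)-2H-pyran-3(6H)-one | CC(C)=CCCC1=CC(=O)COC1 | intermediate
7 | (3S)-5-(4-methylpent-3-en-1-yl)-3,6-dihydro-2H-pyran-3-ol | CC(C)=CCCC1=C[C@H](O)COC1 | intermediate
8 | but-2-yn-1-ol | CC#CCO | starting material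
9 | sodium 2,2-bis(2-methoxyethoxy)-3-methyl-2,5-dihydro-1,2-oxaaluminol-2-uide (cyclic (Z)-alkenylaluminate) | [Na+].COCCO[Al-]1(OCCOC)OC/C=C\1C | intermediate
10 | (2Z)-3-iodobut-2-en-1-ol | OC/C=C(/C)I | intermediate
11 | ethyl but-3-enoate | C=CCC(=O)OCC | starting material
12 | ethyl 4-(9-borabicyclo[3.3.1]nonan-9-yl)butanoate | CCOC(=O)CCCB1C2CCCC1CCC2 | intermediate
13 | ethyl (5Z)-7-hydroxy-5-methylhept-5-enoate | CCOC(=O)CCC/C(C)=C\CO | intermediate
14 | ethyl (5Z)-5-methyl-7-oxohept-5-enoate | CCOC(=O)CCC/C(C)=C\C=O | intermediate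
15 | ethyl (5Z)-5-methylocta-5,7-dienoate | CCOC(=O)CCC/C(C)=C\C=C | intermediate
16 | (5Z)-5-methylocta-5,7-dienoic acid | OC(=O)CCC/C(C)=C\C=C | intermediate
17 | (3S)-5-(4-methylpent-3-en-1-yl)-3,6-dihydro-2H-pyran-3-yl (5Z)-5-methylocta-5,7-dienoate | CC(C)=CCCC1=C[C@H](OC(=O)CCC/C(C)=C\C=C)COC1 | intermediate
18 | (1E,5Z)-trimethylsilyl ketene acetal of ester 17 (alkyl chain cis to the pyranyloxy group) | CC(C)=CCCC1=C[C@H](O/C(O[Si](C)(C)C)=C\CC/C(C)=C\C=C)COC1 | intermediate
19 | trimethylsilyl (2R,5Z)-5-methyl-2-[(3S)-3-(4-methylpent-3-en-1-yl)-3,6-dihydro-2H-pyran-3-yl]octa-5,7-dienoate | CC(C)=CCC[C@@]1(COCC=C1)[C@@H](CC/C(C)=C\C=C)C(=O)O[Si](C)(C)C | intermediate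
20 | (2R,5Z)-5-methyl-2-[(3S)-3-(4-methylpent-3-en-1-yl)-3,6-dihydro-2H-pyran-3-yl]octa-5,7-dienoic acid | CC(C)=CCC[C@@]1(COCC=C1)[C@@H](CC/C(C)=C\C=C)C(=O)O | intermediate
21 | (2R,5Z)-5-methyl-2-[(3S)-3-(4-methylpent-3-en-1-yl)-6-oxo-3,6-dihydro-2H-pyran-3-yl]octa-5,7-dienoic acid | CC(C)=CCC[C@@]1(COC(=O)C=C1)[C@@H](CC/C(C)=C\C=C)C(=O)O | intermediate
22 | (2R,5Z)-5-methyl-2-[(3S)-3-(4-methylpent-3-en-1-yl)-6-oxo-3,6-dihydro-2H-pyran-3-yl]octa-5,7-dienoyl chloride | CC(C)=CCC[C@@]1(COC(=O)C=C1)[C@@H](CC/C(C)=C\C=C)C(=O)Cl | intermediate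
23 | (5S)-5-(4-methylpent-3-en-1-yl)-5-[(4R,7Z)-7-methyl-3-oxodeca-1,7,9-trien-4-yl]-5,6-dihydro-2H-pyran-2-one | CC(C)=CCC[C@@]1(COC(=O)C=C1)[C@@H](CC/C(C)=C\C=C)C(=O)C=C | intermediate
24 | (4aR,8R,8aS)-8-[(3Z)-3-methylhexa-3,5-dien-1-yl]-8a-(4-methylpent-3-en-1-yl)hexahydro-1H-isochromene-3,7(4H,8H)-dione (cis-fused) | CC(C)=CCC[C@]12COC(=O)C[C@H]1CCC(=O)[C@@H]2CC/C(C)=C\C=C | intermediate
25 | (2S,4a'R,8'R,8a'S)-8'-[(3Z)-3-methylhexa-3,5-dien-1-yl]-8a'-(4-methylpent-3-en-1-yl)hexahydrospiro[oxirane-2,7'-isochromen]-3'(4'H)-one | CC(C)=CCC[C@]12COC(=O)C[C@H]1CC[C@@]1(CO1)[C@@H]2CC/C(C)=C\C=C | intermediate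
26 | (2S,4a'R,8'R,8a'S)-8'-[(3Z)-3-methylhexa-3,5-dien-1-yl]-8a'-(4-methylpent-3-en-1-yl)octahydrospiro[oxirane-2,7'-isochromen]-3'-ol (lactol, both C3' epimers) | CC(C)=CCC[C@]12COC(O)C[C@H]1CC[C@@]1(CO1)[C@@H]2CC/C(C)=C\C=C | intermediate
27 | [(3S,4R,5S,6R)-6-[(2Z)-3-iodobut-2-en-1-yl]-4-[(3Z)-3-methylhexa-3,5-dien-1-yl]-5-(4-methylpent-3-en-1-yl)-1-oxaspiro[2.5]octan-5-yl]methanol | CC(C)=CCC[C@]1(CO)[C@@H](C/C=C(/C)I)CC[C@@]2(CO2)[C@@H]1CC/C(C)=C\C=C | intermediate
28 | bis(9-borabicyclo[3.3.1]nonan-9-yl) adduct of 27 (B-alkyl borane at the terminal diene carbon, O-borinate at the hydroxymethyl group) | CC(C)=CCC[C@]1(COB3C4CCCC3CCC4)[C@@H](C/C=C(/C)I)CC[C@@]2(CO2)[C@@H]1CC/C(C)=C\CCB1C2CCCC1CCC2 | intermediate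
29 | [(1R,3Z,7Z,11R,12S,15S)-4,8-dimethyl-15-(4-methylpent-3-en-1-yl)spiro[bicyclo[9.3.1]pentadeca-3,7-diene-12,2'-oxiran]-15-yl]methanol | CC(C)=CCC[C@]1(CO)[C@H]2C/C=C(/C)CC/C=C(/C)CC[C@H]1[C@@]1(CC2)CO1 | intermediate
30 | (1R,3Z,7Z,11R,12S,15S)-4,8-dimethyl-15-(4-methylpent-3-en-1-yl)spiro[bicyclo[9.3.1]pentadeca-3,7-diene-12,2'-oxirane]-15-carbaldehyde | CC(C)=CCC[C@]1(C=O)[C@H]2C/C=C(/C)CC/C=C(/C)CC[C@H]1[C@@]1(CC2)CO1 | target

**Step count and risks**

Total steps: 18. Longest linear sequence: 15 steps (from 8 through steps 4–18 to 30).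

Steps most likely to fail, in order of risk:

Step 13. The hydroxyallyl radical may be reduced further to the saturated ethyl ketone before it cyclises, or electron transfer to the aliphatic enone may be too slow, so that the ring is not closed. The fallback sets out from acid 21 and comes back at 24. Acid chloride 22 would be coupled with MeZnCl (Pd(PPh3)4, THF) to give the methyl ketone F1. Kinetic enolisation on the methyl side (LiN(i-Pr)2, Me3SiCl, THF, −78 °C) would give the silyl enol ether F2. Simmons–Smith cyclopropanation of the electron-rich enol ether (Et2Zn, CH2I2, CH2Cl2, 0 °C) would give the siloxycyclopropane F3. One-electron oxidation with Fe(NO3)3 in DMF in the presence of 1,4-cyclohexadiene would open the strained ring to the primary β-keto radical at C14, which closes onto C1 of the lactone in the same 6-exo mode and is quenched by hydrogen transfer to give 24.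

Step 17. Intermolecular coupling may outrun ring closure (oligomerisation), and the alkylpalladium intermediate may be lost by protodeboronation or β-hydride elimination while the strained trans-bridged ring forms. The fallback sets out from 27 and comes back at 29. Hydroboration of the diene terminus with 9-BBN and oxidation with NaBO3 would give the diol F4. Appel bromination (CBr4, PPh3, 0 °C), selective for the unhindered primary hydroxyl over the neopentyl one, would give the primary bromide F5. A nickel-catalysed reductive cross-electrophile coupling of the alkenyl iodide with the alkyl bromide (NiBr2(dme), 4,4'-di-tert-butyl-2,2'-bipyridine, Zn, NaI, DMA, slow addition) would then close the C4–C5 bond to give 29.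

Step 16. The hindered iodo ylide may act as a base on the lactol and not as an olefinating agent (low conversion), the freed alkoxide may attack the neighbouring oxirane, and the Z selectivity may erode. The fallback sets out from lactol 26 and comes back at 29. Ramirez olefination (CBr4, PPh3, Zn, CH2Cl2) of the open hydroxy aldehyde would give the 1,1-dibromoalkene F6. A trans-selective Negishi monomethylation (MeZnCl, Pd(DPEphos)Cl2, THF), which replaces the bromine trans to the alkyl chain, would give the (Z)-bromoalkene F7 with bromine cis to C2. F7 would be carried through the hydroboration and Suzuki–Miyaura ring closure of step 17 to give 29.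

**Further compounds**

F1 | step 13 | (5S)-5-(4-methylpent-3-en-1-yl)-5-[(3R,6Z)-6-methyl-2-oxonona-6,8-dien-3-yl]-5,6-dihydro-2H-pyran-2-one | CC(C)=CCC[C@@]1(COC(=O)C=C1)[C@@H](CC/C(C)=C\C=C)C(C)=O
F2 | step 13 | (5S)-5-(4-methylpent-3-en-1-yl)-5-[(3R,6Z)-6-methyl-2-(trimethylsilyloxy)nona-1,6,8-trien-3-yl]-5,6-dihydro-2H-pyran-2-one | CC(C)=CCC[C@@]1(COC(=O)C=C1)[C@@H](CC/C(C)=C\C=C)C(=C)O[Si](C)(C)C
F3 | step 13 | (5S)-5-[(1R,4Z)-4-methyl-1-[1-(trimethylsilyloxy)cyclopropyl]hepta-4,6-dien-1-yl]-5-(4-methylpent-3-en-1-yl)-5,6-dihydro-2H-pyran-2-one | CC(C)=CCC[C@@]1(COC(=O)C=C1)[C@@H](CC/C(C)=C\C=C)C1(O[Si](C)(C)C)CC1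
F4 | step 17 | (3Z)-6-[(3S,4R,5S,6R)-5-(hydroxymethyl)-6-[(2Z)-3-iodobut-2-en-1-yl]-5-(4-methylpent-3-en-1-yl)-1-oxaspiro[2.5]octan-4-yl]-4-methylhex-3-en-1-ol | CC(C)=CCC[C@]1(CO)[C@@H](C/C=C(/C)I)CC[C@@]2(CO2)[C@@H]1CC/C(C)=C\CCO
F5 | step 17 | [(3S,4R,5S,6R)-4-[(3Z)-6-bromo-3-methylhex-3-en-1-yl]-6-[(2Z)-3-iodobut-2-en-1-yl]-5-(4-methylpent-3-en-1-yl)-1-oxaspiro[2.5]octan-5-yl]methanol | CC(C)=CCC[C@]1(CO)[C@@H](C/C=C(/C)I)CC[C@@]2(CO2)[C@@H]1CC/C(C)=C\CCBr
F6 | step 16 | [(3S,4R,5S,6R)-6-(3,3-dibromoprop-2-en-1-yl)-4-[(3Z)-3-methylhexa-3,5-dien-1-yl]-5-(4-methylpent-3-en-1-yl)-1-oxaspiro[2.5]octan-5-yl]methanol | CC(C)=CCC[C@]1(CO)[C@@H](CC=C(Br)Br)CC[C@@]2(CO2)[C@@H]1CC/C(C)=C\C=C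
F7 | step 16 | [(3S,4R,5S,6R)-6-[(2Z)-3-bromobut-2-en-1-yl]-4-[(3Z)-3-methylhexa-3,5-dien-1-yl]-5-(4-methylpent-3-en-1-yl)-1-oxaspiro[2.5]octan-5-yl]methanol | CC(C)=CCC[C@]1(CO)[C@@H](C/C=C(/C)Br)CC[C@@]2(CO2)[C@@H]1CC/C(C)=C\C=C
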